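**Retrosynthetic overview**
1. Numbering: chain C1 (alkyne CH) to C15 (CH3); ring A = O/C7/C8/C9/C10, ring B = O/C9/C10/C11/C12. C8–Br and C13–Br ⇒ C–OH (two Appel inversions). C6=C7 ⇒ aldol condensation of bicyclic ketone 19 (C7H2, C8=O) with skipped enynal 25.
2. 19 ⇒ tricyclic keto lactone 16, in which a CO2 unit bridges C9 and the oxygen on C13. It leaves as CO2 through the β-keto acid and frees the C13 alcohol.
3. 16 ⇒ acyclic diazo aldehyde 13. A Rh carbenoid at C9 gives a cyclic carbonyl ylide, so the temporary six-ring lactone closes first. Intramolecular [3+2] with the O-vinyl group then closes rings A and B together through C9–C10 and C11–C12.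
4. Enabling feature: in ring B the ring oxygen is flanked by C9 and C12 (a C–O–C carbonyl-ylide unit). It faces the C10–C11 two-carbon unit, whose C10 bears the ring-A oxygen (a vinyl ether). The ylide termini carry the two bromomethine carbons C8 and C13, which can be a ketone and an acyloxy carbon. C8–C7–O therefore becomes the tether and C9–CO–O–C13 the removable ring.
5. 13 ⇒ ethyl glycolate, butyl vinyl ether, tert-butyl acetate and (R)-butane-1,2-diol; 25 ⇒ but-3-yn-1-ol and ethynyltrimethylsilane.

Key step: step 8

Assumption: compounds marked as starting material are taken as purchasable, and [Rh] in the SMILES of 14 stands for the Rh2(OAc)4 core.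

**Step 1**
Reactants: 1 ethyl glycolate; 2 butyl vinyl ether
Product: 3 ethyl 2-(vinyloxy)acetate
Conditions: Pd(OAc)2 (2 mol %), 1,10-phenanthroline (2.5 mol %), 2 (10 equiv, neat), 60 °C
Reagents that add atoms: none
Why: Pd(II)-catalysed transfer vinylation (transetherification) of a primary alcohol runs under neutral conditions that spare the ester, and the excess of 2 drives the equilibrium to the vinyl ether that becomes C10=C11.

**Step 2**
Reactants: 3 ethyl 2-(vinyloxy)acetate; 4 tert-butyl acetate
Product: 6 tert-butyl 3-oxo-4-(vinyloxy)butanoate, via lithium enolate of tert-butyl acetate 5 (not isolated)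
Conditions: LDA (2.2 equiv), 4 (2.2 equiv), THF, −78 °C; then 3, −78 to −20 °C; AcOH
Reagents that add atoms: none
Why: In this crossed Claisen condensation the tert-butyl acetate enolate, which does not self-condense at −78 °C, is acylated by the activated α-alkoxy ester, and the second equivalent of enolate deprotonates the β-keto ester so that the reaction stops there.

**Step 3**
Reactants: 7 (R)-butane-1,2-diol
Product: 8 (R)-1-[(tert-butyldimethylsilyl)oxy]butan-2-ol
Conditions: TBSCl (1.05 equiv), imidazole (2 equiv), CH2Cl2, 0 °C
Reagents that add atoms: tert-butyldimethylsilyl chloride, CC(C)(C)[Si](C)(C)Cl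
Why: Silylation with the bulky chlorosilane is selective for the primary hydroxyl, and the purchased stereocentre (future C13) is not touched.

**Step 4**
Reactants: 6 tert-butyl 3-oxo-4-(vinyloxy)butanoate; 8 (R)-1-[(tert-butyldimethylsilyl)oxy]butan-2-ol
Product: 10 (R)-1-[(tert-butyldimethylsilyl)oxy]butan-2-yl 3-oxo-4-(vinyloxy)butanoate, via acylketene 9 (not isolated)
Conditions: toluene, 110 °C, t-BuOH distilled off
Reagents that add atoms: none
Why: In this thermal transacetoacetylation the tert-butyl β-keto ester loses tert-butanol to give acylketene 9, which the secondary alcohol traps under neutral conditions that keep the vinyl ether, the silyl ether and the C13–O bond (retention) intact.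

**Step 5**
Reactants: 10 (R)-1-[(tert-butyldimethylsilyl)oxy]butan-2-yl 3-oxo-4-(vinyloxy)butanoate
Product: 11 (R)-1-[(tert-butyldimethylsilyl)oxy]butan-2-yl 2-diazo-3-oxo-4-(vinyloxy)butanoate
Conditions: p-ABSA (1.1 equiv), Et3N, MeCN, 0 °C to rt
Reagents that add atoms: 4-acetamidobenzenesulfonyl azide, CC(=O)Nc1ccc(cc1)S(=O)(=O)N=[N+]=[N-]
Why: Regitz diazo transfer onto the doubly activated methylene (future C9) is reliable for β-keto esters and needs only a mild amine base.

**Step 6**
Reactants: 11 (R)-1-[(tert-butyldimethylsilyl)oxy]butan-2-yl 2-diazo-3-oxo-4-(vinyloxy)butanoate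
Product: 12 (R)-1-hydroxybutan-2-yl 2-diazo-3-oxo-4-(vinyloxy)butanoate
Conditions: TBAF/AcOH (1:1, 1.2 equiv), THF, 0 °C
Reagents that add atoms: none
Why: Fluoride desilylation buffered with acetic acid stays near neutral, so the vinyl ether is not hydrolysed and 1,2-acyl migration of the poorly electrophilic diazo ester to the freed primary alcohol is held back.

**Step 7**
Reactants: 12 (R)-1-hydroxybutan-2-yl 2-diazo-3-oxo-4-(vinyloxy)butanoate
Product: 13 (R)-1-oxobutan-2-yl 2-diazo-3-oxo-4-(vinyloxy)butanoate
Conditions: Dess–Martin periodinane, pyridine, CH2Cl2, 0 °C; used directly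
Reagents that add atoms: none
Why: Dess–Martin oxidation buffered with pyridine gives the α-acyloxy aldehyde without strong acid or base, so the vinyl ether, the diazo group and the configuration at C13 should survive.

**Step 8**
Reactants: 13 (R)-1-oxobutan-2-yl 2-diazo-3-oxo-4-(vinyloxy)butanoate
Product: 16 tricyclic keto lactone (9R,10S,12R,13R), via rhodium carbenoid 14 (not isolated), via cyclic carbonyl ylide 15 (not isolated)
Conditions: Rh2(OAc)4 (2 mol %), 4 Å MS, PhH (0.005 M), 80 °C, slow addition of 13
Reagents that add atoms: none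
Why: Rh2(OAc)4 expels N2 from 13 to give the electrophilic carbenoid 14 at C9, the lone pair of the ester-tethered aldehyde oxygen attacks it to give the cyclic carbonyl ylide 15, and the O-vinyl group adds across C9 and C12 of this dipole in a concerted suprafacial [π4s+π2s] step, so that C9–O, C9–C10 and C11–C12 are made in one operation. The closest known reaction type is the Rh(II)-catalysed tandem carbonyl ylide formation–intramolecular 1,3-dipolar cycloaddition of α-diazo-β-dicarbonyl compounds, and ylides that bear two acyl groups on one terminus are known to react under LUMO(dipole) control with electron-rich alkenes such as vinyl ethers. The temporary 1,4-dioxan-2-one ring closes first by attack of the carbonyl oxygen on the carbenoid through a six-membered arrangement, ring B is the five-membered ring of the cycloaddition itself, and ring A closes in the fused mode over the three-atom tether C8(=O)–C7H2–O, with the internal alkene carbon C10 bonding to the tether-bearing terminus C9. C9 and C10 come out cis because the addition is suprafacial and the short tether can only reach the position syn to the oxygen bridge, while C12 is controlled by the temporary ring, which holds C13 on the inner side of the C9–O–C12 unit and leaves the C8 tether on the outer side, so that C13 and C8 end up trans across ring B (side chain on the convex face), the opposite of what a free W-shaped ylide would give. The absolute sense comes from the C13 stereocentre next to the cationic terminus, because the alkene adds to the ylide face anti to the ethyl group, which places C11 and ethyl trans on the lactone ring and therefore C12–O and C13–O syn, as the later inversion at C13 requires. The step needs chemoselectivity for carbonyl capture over cyclopropanation of the vinyl ether, which rests on the low cyclopropanating power of doubly acceptor-substituted carbenoids, on the favoured six-ring ylide closure and on slow addition at high dilution, and it needs the fused regiochemistry, which tether length and polarity (nucleophilic C11 to the cationic terminus C12) both secure.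

**Step 9**
Reactants: 16 tricyclic keto lactone (9R,10S,12R,13R)
Product: 18 (3aR,5R,6aS)-5-[(1R)-1-hydroxypropyl]tetrahydrofuro[3,2-b]furan-3(2H)-one, via β-keto acid 17 (not isolated)
Conditions: 1 M H2SO4, 1,4-dioxane, 80 °C
Reagents that add atoms: none
Why: Acid-catalysed acyl–oxygen hydrolysis of the strained bridged lactone gives β-keto acid 17, which decarboxylates through the usual cyclic transition state; ketonisation of the C8=C9 enol can only give the cis-fused bicyclo[3.3.0] system, so C9–H is set cis to C10–H while the C13–O bond is kept with retention.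

**Step 10**
Reactants: 18 (3aR,5R,6aS)-5-[(1R)-1-hydroxypropyl]tetrahydrofuro[3,2-b]furan-3(2H)-one
Product: 19 (3aR,5R,6aS)-5-[(1S)-1-bromopropyl]tetrahydrofuro[3,2-b]furan-3(2H)-one
Conditions: CBr4, (n-Oct)3P, toluene, 70 °C
Reagents that add atoms: carbon tetrabromide, BrC(Br)(Br)Br
Why: The Appel reaction of a secondary carbinol next to a cyclic ether oxygen proceeds by SN2 displacement of the oxyphosphonium group, so (13R)-OH becomes (13S)-Br, and the robust ketone tolerates the heating this hindered centre needs.

**Step 11**
Reactants: 20 but-3-yn-1-ol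
Product: 21 4-iodobut-3-yn-1-ol
Conditions: NIS, AgNO3 (10 mol %), acetone, rt
Reagents that add atoms: N-iodosuccinimide, O=C1CCC(=O)N1I
Why: Silver-catalysed electrophilic iodination of a terminal alkyne is selective for the sp C–H bond and tolerates the free alcohol.

**Step 12**
Reactants: 21 4-iodobut-3-yn-1-ol
Product: 22 (Z)-4-iodobut-3-en-1-ol
Conditions: 2-nitrobenzenesulfonohydrazide (NBSH), Et3N, THF/i-PrOH, rt
Reagents that add atoms: none
Why: Diimide reduction adds H2 in a concerted syn fashion to the iodoalkyne and so sets the Z geometry of the future C3=C4 bond without cleaving the C–I bond.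

**Step 13**
Reactants: 22 (Z)-4-iodobut-3-en-1-ol; 23 ethynyltrimethylsilane
Product: 24 (Z)-6-(trimethylsilyl)hex-3-en-5-yn-1-ol
Conditions: PdCl2(PPh3)2 (2 mol %), CuI (4 mol %), i-Pr2NH, THF, rt
Reagents that add atoms: none
Why: Sonogashira coupling of a vinyl iodide proceeds with retention of the alkene geometry and gives the Z-enyne.

**Step 14**
Reactants: 24 (Z)-6-(trimethylsilyl)hex-3-en-5-yn-1-ol
Product: 25 (Z)-6-(trimethylsilyl)hex-3-en-5-ynal
Conditions: Dess–Martin periodinane, pyridine, CH2Cl2, 0 °C; used directly
Reagents that add atoms: none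
Why: Buffered Dess–Martin oxidation is the mildest access to a β,γ-unsaturated aldehyde and should avoid migration of the Z double bond into conjugation.

**Step 15**
Reactants: 19 (3aR,5R,6aS)-5-[(1S)-1-bromopropyl]tetrahydrofuro[3,2-b]furan-3(2H)-one; 25 (Z)-6-(trimethylsilyl)hex-3-en-5-ynal
Product: 27 aldol adduct (mixture at C6 and C7), via lithium enolate of ketone 26 (not isolated)
Conditions: LiHMDS (1.05 equiv), THF, −78 °C; then 25, −78 °C, short contact; AcOH/THF at −78 °C
Reagents that add atoms: none
Why: In this directed aldol addition kinetic deprotonation takes the less hindered C7 methylene rather than the C9 methine, addition to the aldehyde at −78 °C should outrun proton transfer, and the two new centres need no control because step 16 removes them.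

**Step 16**
Reactants: 27 aldol adduct (mixture at C6 and C7)
Product: 29 (Z)-enone (6Z,9R,10S,12R,13S), via mesylate 28 (not isolated)
Conditions: MsCl, Et3N, CH2Cl2, −30 to 0 °C
Reagents that add atoms: none
Why: Mesylation followed by E1cB elimination through the C7 enolate converges both aldol diastereomers on the more stable Z-alkylidene furanone (chain syn to the ring oxygen and away from the C8 carbonyl), and the weak base at low temperature should leave the doubly allylic C5H2 alone.

**Step 17**
Reactants: 29 (Z)-enone (6Z,9R,10S,12R,13S)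
Product: 30 silylated allylic alcohol (8R,9S,10S,12R,13S)
Conditions: NaBH4, CeCl3·7H2O, MeOH, −78 °C
Reagents that add atoms: none
Why: Luche reduction gives clean 1,2-addition, and hydride attacks C8 from the convex face, anti to the C9–O bond and to ring B, so the hydroxyl ends up on the concave face (8R).

**Step 18**
Reactants: 30 silylated allylic alcohol (8R,9S,10S,12R,13S)
Product: 31 terminal-alkyne allylic alcohol (8R,9S,10S,12R,13S)
Conditions: K2CO3 (0.2 equiv), MeOH, 0 °C
Reagents that add atoms: none
Why: Carbonate-catalysed methanolysis removes the alkynyl silane under conditions too mild to affect the secondary bromide, the enol ether or the skipped diene unit, and it is placed before the base-sensitive allylic bromide exists.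

**Step 19**
Reactants: 31 terminal-alkyne allylic alcohol (8R,9S,10S,12R,13S)
Product: 32 target (8S,9R,10S,12R,13S)
Conditions: CBr4, PPh3, 2,6-lutidine, CH2Cl2, −20 to 0 °C
Reagents that add atoms: carbon tetrabromide, BrC(Br)(Br)Br
Why: In this Appel reaction bromide attacks C8 from the open convex face anti to the concave oxyphosphonium group (SN2, 8R-OH to 8S-Br); ionisation is disfavoured because the ring oxygen sits on the central carbon of the allyl system, and the lutidine buffer protects the enol ether.

**Compound list**
1 | ethyl glycolate | CCOC(=O)CO | starting material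
2 | butyl vinyl ether | C=COCCCC | starting material
3 | ethyl 2-(vinyloxy)acetate | C=COCC(=O)OCC | intermediate
4 | tert-butyl acetate | CC(=O)OC(C)(C)C | starting material
5 | lithium enolate of tert-butyl acetate (not isolated) | [Li+].[O-]C(=C)OC(C)(C)C | intermediate
6 | tert-butyl 3-oxo-4-(vinyloxy)butanoate | C=COCC(=O)CC(=O)OC(C)(C)C | intermediate
7 | (R)-butane-1,2-diol | CC[C@@H](O)CO | starting material
8 | (R)-1-[(tert-butyldimethylsilyl)oxy]butan-2-ol | CC[C@@H](O)CO[Si](C)(C)C(C)(C)C | intermediate
9 | (vinyloxy)acetylketene (not isolated) | C=COCC(=O)C=C=O | intermediate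
10 | (R)-1-[(tert-butyldimethylsilyl)oxy]butan-2-yl 3-oxo-4-(vinyloxy)butanoate | C=COCC(=O)CC(=O)O[C@H](CC)CO[Si](C)(C)C(C)(C)C | intermediate
11 | (R)-1-[(tert-butyldimethylsilyl)oxy]butan-2-yl 2-diazo-3-oxo-4-(vinyloxy)butanoate | C=COCC(=O)C(=[N+]=[N-])C(=O)O[C@H](CC)CO[Si](C)(C)C(C)(C)C | intermediate
12 | (R)-1-hydroxybutan-2-yl 2-diazo-3-oxo-4-(vinyloxy)butanoate | C=COCC(=O)C(=[N+]=[N-])C(=O)O[C@H](CC)CO | intermediate
13 | (R)-1-oxobutan-2-yl 2-diazo-3-oxo-4-(vinyloxy)butanoate | C=COCC(=O)C(=[N+]=[N-])C(=O)O[C@H](CC)C=O | intermediate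
14 | rhodium carbenoid at C9 (not isolated; [Rh] = Rh2(OAc)4 core) | C=COCC(=O)C(=[Rh])C(=O)O[C@H](CC)C=O | intermediate
15 | cyclic carbonyl ylide: six-membered 2-oxo-1,4-dioxane ring with C9 carbanion, O+=C12H and (13R)-ethyl; C9 bears the (vinyloxy)acetyl group (not isolated) | C=COCC(=O)[C-]1[O+]=C[C@@H](CC)OC1=O | intermediate
16 | tricyclic keto lactone (9R,10S,12R,13R): cis-fused tetrahydrofuro[3,2-b]furan-3(2H)-one whose ring-fusion carbon C9 carries a carboxyl carbon lactonised onto the oxygen at C13 (3,8-dioxabicyclo[3.2.1]octan-2-one unit; ethyl trans to C11 on the lactone ring) | C1O[C@H]2C[C@H]3O[C@]2(C1=O)C(=O)O[C@@H]3CC | intermediate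
17 | β-keto acid: 18 with CO2H in place of H at C9 (not isolated) | C1O[C@H]2C[C@H]([C@H](O)CC)O[C@]2(C1=O)C(=O)O | intermediate
18 | (3aR,5R,6aS)-5-[(1R)-1-hydroxypropyl]tetrahydrofuro[3,2-b]furan-3(2H)-one (cis-fused, side chain on the convex face) | C1O[C@H]2C[C@H]([C@H](O)CC)O[C@H]2C1=O | intermediate
19 | (3aR,5R,6aS)-5-[(1S)-1-bromopropyl]tetrahydrofuro[3,2-b]furan-3(2H)-one | C1O[C@H]2C[C@H]([C@@H](Br)CC)O[C@H]2C1=O | intermediate
20 | but-3-yn-1-ol | C#CCCO | starting material
21 | 4-iodobut-3-yn-1-ol | OCCC#CI | intermediate
22 | (Z)-4-iodobut-3-en-1-ol | OCC/C=C\I | intermediate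
23 | ethynyltrimethylsilane | C#C[Si](C)(C)C | starting material
24 | (Z)-6-(trimethylsilyl)hex-3-en-5-yn-1-ol | OCC/C=C\C#C[Si](C)(C)C | intermediate
25 | (Z)-6-(trimethylsilyl)hex-3-en-5-ynal | O=CC/C=C\C#C[Si](C)(C)C | intermediate
26 | lithium C7=C8 enolate of 19 (not isolated) | [Li+].C1O[C@H]2C[C@H]([C@@H](Br)CC)O[C@H]2C=1[O-] | intermediate
27 | aldol adduct: 19 bearing at C7 a (3Z)-1-hydroxy-6-(trimethylsilyl)hex-3-en-5-yn-1-yl group (C6 and C7 unassigned, mixture; 9R,10S,12R,13S) | C[Si](C)(C)C#C/C=C\CC(O)C1O[C@H]2C[C@H]([C@@H](Br)CC)O[C@H]2C1=O | intermediate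
28 | C6 mesylate of 27 (not isolated) | C[Si](C)(C)C#C/C=C\CC(OS(C)(=O)=O)C1O[C@H]2C[C@H]([C@@H](Br)CC)O[C@H]2C1=O | intermediate
29 | (2Z,3aR,5R,6aS)-5-[(1S)-1-bromopropyl]-2-[(3Z)-6-(trimethylsilyl)hex-3-en-5-yn-1-ylidene]tetrahydrofuro[3,2-b]furan-3(2H)-one | C[Si](C)(C)C#C/C=C\C/C=C1\O[C@H]2C[C@H]([C@@H](Br)CC)O[C@H]2C1=O | intermediate
30 | allylic alcohol from 29, C8–OH on the concave face (3Z,6Z,8R,9S,10S,12R,13S), alkyne silylated | C[Si](C)(C)C#C/C=C\C/C=C1\O[C@H]2C[C@H]([C@@H](Br)CC)O[C@H]2[C@H]1O | intermediate
31 | the same allylic alcohol with free terminal alkyne (3Z,6Z,8R,9S,10S,12R,13S) | C#C/C=C\C/C=C1\O[C@H]2C[C@H]([C@@H](Br)CC)O[C@H]2[C@H]1O | intermediate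
32 | target, (3Z,6Z,8S,9R,10S,12R,13S)-8,13-dibromo-7,10:9,12-diepoxypentadeca-3,6-dien-1-yne | C#C/C=C\C/C=C1\O[C@H]2C[C@H]([C@@H](Br)CC)O[C@H]2[C@@H]1Br | target

**Step count**
Total step count: 19. Longest linear sequence: 14 (steps 1, 2, 4–10, 15–19).

**Steps most likely to fail**

**Step 8.**
- What may go wrong: The carbenoid may be intercepted by its own vinyl ether (cyclopropanation or C-attack) before the ester has turned into the rotamer that lets the aldehyde oxygen reach C9. The ethyl group may also bias the two ylide faces too weakly.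
- Fallback concept: The alkene is taken out of the diazo compound, so that ylide closure competes only with an intermolecular alkene, and ring A is closed afterwards. The fallback sets out from 8 and returns at 16.
- Building the diazo aldehyde: Thermal transesterification of purchased ethyl 4-chloroacetoacetate with 8 gives (R)-1-[(tert-butyldimethylsilyl)oxy]butan-2-yl 4-chloro-3-oxobutanoate F1. Regitz diazo transfer gives the 4-chloro-2-diazo-3-oxobutanoate F2. Buffered TBAF gives (R)-1-hydroxybutan-2-yl 4-chloro-2-diazo-3-oxobutanoate F3. Dess–Martin oxidation gives (R)-1-oxobutan-2-yl 4-chloro-2-diazo-3-oxobutanoate F4.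
- Cycloaddition and ring closure: Rh2(OAc)4 in the presence of excess trimethyl(vinyloxy)silane forms the same type of cyclic ylide. Known intermolecular cycloaddition to the electron-rich alkene still makes C9–C10 and C11–C12 together and gives the exo-silyloxy chloromethyl ketone adduct F5. Fluoride then frees the C10 alkoxide, which displaces the α-keto chloride (5-exo-tet) to close ring A and give 16.

**Step 15.**
- What may go wrong: Proton transfer from the doubly activated CH2 of 25 to the enolate, and base-induced migration of the Z double bond into conjugation, may outrun C–C bond formation.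
- Fallback concept: The chain is built stepwise from a robust aldehyde, and the skipped enyne is made only after the ketone has been reduced. The fallback sets out from 19 and returns at 31.
- Through the diol: The enolate 26 is added to purchased 3-[(tert-butyldimethylsilyl)oxy]propanal to give the silyloxypropyl aldol F6. MsCl/Et3N gives the (Z)-silyloxypropylidene enone F7. Luche reduction gives the concave allylic alcohol F8. TBAF gives the diol F9.
- From the aldehyde to the enyne: TEMPO/PhI(OAc)2 oxidises only the primary alcohol to the aldehyde F10. Peterson olefination with lithiated 1,3-bis(triisopropylsilyl)propyne gives the (Z)-triisopropylsilyl enyne F11. TBAF gives 31.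

**Step 19.**
- What may go wrong: Allylic transposition (SN2′ attack at C6), ionisation with loss of configuration at C8, or acid-induced destruction of the enol ether within the oxyphosphonium ion pair may compete with direct displacement.
- Fallback: Activation is separated from displacement. The fallback sets out from 31 and returns at 32. Chloromethanesulfonyl chloride and 2,6-lutidine at low temperature give the isolable C8 chloromethanesulfonate F12. This is displaced by soluble LiBr in THF in a separate, phosphine-free and acid-free SN2 step from the convex face.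

**Further compounds**
F1 | step 8 | (R)-1-[(tert-butyldimethylsilyl)oxy]butan-2-yl 4-chloro-3-oxobutanoate | ClCC(=O)CC(=O)O[C@H](CC)CO[Si](C)(C)C(C)(C)C
F2 | step 8 | (R)-1-[(tert-butyldimethylsilyl)oxy]butan-2-yl 4-chloro-2-diazo-3-oxobutanoate | ClCC(=O)C(=[N+]=[N-])C(=O)O[C@H](CC)CO[Si](C)(C)C(C)(C)C
F3 | step 8 | (R)-1-hydroxybutan-2-yl 4-chloro-2-diazo-3-oxobutanoate | ClCC(=O)C(=[N+]=[N-])C(=O)O[C@H](CC)CO
F4 | step 8 | (R)-1-oxobutan-2-yl 4-chloro-2-diazo-3-oxobutanoate | ClCC(=O)C(=[N+]=[N-])C(=O)O[C@H](CC)C=O
F5 | step 8 | exo-silyloxy chloromethyl ketone adduct (3,8-dioxabicyclo[3.2.1]octan-2-one with chloroacetyl at C9 and OSiMe3 at C10 syn to the oxygen bridge) | C[Si](C)(C)O[C@H]1C[C@H]2O[C@]1(C(=O)CCl)C(=O)O[C@@H]2CC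
F6 | step 15 | silyloxypropyl aldol (C6 and C7 unassigned) | CC(C)(C)[Si](C)(C)OCCC(O)C1O[C@H]2C[C@H]([C@@H](Br)CC)O[C@H]2C1=O
F7 | step 15 | (Z)-silyloxypropylidene enone | CC(C)(C)[Si](C)(C)OCC/C=C1\O[C@H]2C[C@H]([C@@H](Br)CC)O[C@H]2C1=O
F8 | step 15 | concave allylic alcohol (8R) with C4 silyl ether | CC(C)(C)[Si](C)(C)OCC/C=C1\O[C@H]2C[C@H]([C@@H](Br)CC)O[C@H]2[C@H]1O
F9 | step 15 | C4,C8-diol | OCC/C=C1\O[C@H]2C[C@H]([C@@H](Br)CC)O[C@H]2[C@H]1O
F10 | step 15 | C4 aldehyde with free C8 alcohol | O=CC/C=C1\O[C@H]2C[C@H]([C@@H](Br)CC)O[C@H]2[C@H]1O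
F11 | step 15 | (Z)-triisopropylsilyl enyne allylic alcohol | CC(C)[Si](C(C)C)(C(C)C)C#C/C=C\C/C=C1\O[C@H]2C[C@H]([C@@H](Br)CC)O[C@H]2[C@H]1O
F12 | step 19 | C8 chloromethanesulfonate of 31 | C#C/C=C\C/C=C1\O[C@H]2C[C@H]([C@@H](Br)CC)O[C@H]2[C@H]1OS(=O)(=O)CCl
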